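**Retrosynthetic overview**
- The target is traced back through hydrogenolysis of three benzyl ethers, a Weinreb ketone synthesis with 2-phenylethylmagnesium bromide, and a dimethyldioxirane oxidation at C3, to an 8-substituted 5,7-bis(benzyloxy)flavone carrying the chain arm as an N-methoxy-N-methylamide.
- Ring C, the only ring built, is cut at C4–C4a: the flavone comes from a (Z)-3-aryloxycinnamic acid by intramolecular Friedel–Crafts acylation. O1–C2 is made before that by oxa-Michael addition of a phenol to ethyl phenylpropiolate.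
- The phenol comes from Weinreb aminolysis of a (4R)-4-alkyl-5,7-bis(benzyloxy)chroman-2-one, which frees exactly one phenol. That lactone comes from 5,7-bis(benzyloxy)coumarin and an arylethyl Grignard reagent by copper-catalysed asymmetric conjugate addition, which sets the only stereocentre.
- Feature: in ring A, O1 sits on C8a between C8 and C4a. C8 carries the benzylic chain stereocentre, so the acyl carbon C4 can bond only to C4a, which is activated by O1, the C5 oxygen and the C7 oxygen.
- Ring order: ring A, the 2-phenyl ring and both chain arenes are bought; the coumarin lactone is a temporary ring opened in step 5; ring C closes in step 8.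

Key step: step 8

Assumption: the sense of induction of the copper–ferrocenyl diphosphine catalyst in step 4 is not presumed, and the ligand antipode that sends the alkyl group to the Re face of C4 (giving 4R) is the one used; the aryloxycinnamate is drawn as the (Z)-isomer expected from anti addition, and any (E)-isomer is carried along because the key step converges both.

**Route**

Step 1
Reactants: 1 5,7-dihydroxycoumarin
Product: 2 5,7-bis(benzyloxy)coumarin
Conditions: BnBr (2.4 equiv), K2CO3, DMF, 60 °C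
Reagents that add atoms: benzyl bromide, BrCc1ccccc1
Why: Williamson ether synthesis on both phenols; the lactone is not opened by carbonate in an aprotic solvent.

Step 2
Reactants: 3 homovanillyl alcohol
Product: 4 2-[4-(benzyloxy)-3-methoxyphenyl]ethanol
Conditions: BnBr (1.05 equiv), K2CO3, acetone, reflux
Reagents that add atoms: benzyl bromide, BrCc1ccccc1
Why: Williamson ether synthesis that is chemoselective for the phenol, since K2CO3 deprotonates the phenol but not the primary alcohol.

Step 3
Reactants: 4 2-[4-(benzyloxy)-3-methoxyphenyl]ethanol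
Product: 5 1-(benzyloxy)-4-(2-bromoethyl)-2-methoxybenzene
Conditions: CBr4, PPh3, CH2Cl2, 0 °C to rt
Reagents that add atoms: carbon tetrabromide, BrC(Br)(Br)Br
Why: Appel reaction converts the primary alcohol into the bromide under neutral conditions that the aryl benzyl ether tolerates.

Step 4
Reactants: 5 1-(benzyloxy)-4-(2-bromoethyl)-2-methoxybenzene; 2 5,7-bis(benzyloxy)coumarin
Product: 7 (4R)-5,7-bis(benzyloxy)-4-{2-[4-(benzyloxy)-3-methoxyphenyl]ethyl}chroman-2-one, via arylethylmagnesium bromide 6 (not isolated)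
Conditions: 5, Mg, Et2O, reflux; then 2, CuBr·SMe2 (5 mol%), (R)-1-[(Sp)-2-(dicyclohexylphosphino)ferrocenyl]ethyldiphenylphosphine or its enantiomer, whichever gives 4R (6 mol%), CH2Cl2, −72 °C; then 1 M HCl, −72 °C to rt
Reagents that add atoms: none
Why: Copper-catalysed asymmetric conjugate addition of a Grignard reagent to a coumarin, a known reaction of this lactone class with ferrocenyl diphosphine ligands, should deliver the arylethyl group to the Re face of C4 under ligand control and so set the 4R centre, while the low temperature and CH2Cl2 suppress 1,2-addition and collapse of the magnesium enolate before the cold acid quench.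

Step 5
Reactants: 7 (4R)-5,7-bis(benzyloxy)-4-{2-[4-(benzyloxy)-3-methoxyphenyl]ethyl}chroman-2-one
Product: 8 (3R)-3-[2,4-bis(benzyloxy)-6-hydroxyphenyl]-5-[4-(benzyloxy)-3-methoxyphenyl]-N-methoxy-N-methylpentanamide
Conditions: MeNH(OMe)·HCl, AlMe3, CH2Cl2, 0 °C to rt; then 1 M HCl, 0 °C
Reagents that add atoms: N,O-dimethylhydroxylamine hydrochloride, CNOC.Cl
Why: Weinreb aminolysis of the aryl ester (lactone) by the aluminium amide made in the flask opens the ring, frees the single phenol that becomes O1 and leaves the stereocentre, which is β to the carbonyl, untouched.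

Step 6
Reactants: 8 (3R)-3-[2,4-bis(benzyloxy)-6-hydroxyphenyl]-5-[4-(benzyloxy)-3-methoxyphenyl]-N-methoxy-N-methylpentanamide; 9 ethyl phenylpropiolate
Product: 10 ethyl (2Z)-3-{3,5-bis(benzyloxy)-2-[(3R)-1-[4-(benzyloxy)-3-methoxyphenyl]-5-[methoxy(methyl)amino]-5-oxopentan-3-yl]phenoxy}-3-phenylprop-2-enoate
Conditions: 9 (1.5 equiv), K2CO3, DMF, 70 °C
Reagents that add atoms: none
Why: Base-mediated oxa-Michael addition of the phenoxide to the β-carbon of the ynoate with anti protonation should give mainly the (Z)-enol ether, in which the aryloxy group and the ester are cis, and the amide and the benzyl ethers are inert to K2CO3.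

Step 7
Reactants: 10 ethyl (2Z)-3-aryloxycinnamate ester
Product: 11 (2Z)-3-{3,5-bis(benzyloxy)-2-[(3R)-1-[4-(benzyloxy)-3-methoxyphenyl]-5-[methoxy(methyl)amino]-5-oxopentan-3-yl]phenoxy}-3-phenylprop-2-enoic acid
Conditions: LiOH, THF/MeOH/H2O, 40 °C; then 1 M HCl to pH 3, 0 °C
Reagents that add atoms: lithium hydroxide, [Li+].[OH-]
Why: Saponification of the ethyl ester under mild conditions should leave the much less electrophilic N-methoxy-N-methylamide intact, and a cold, brief acidification avoids hydrolysis of the enol ether.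

Step 8
Reactants: 11 (2Z)-3-aryloxycinnamic acid
Product: 13 (3R)-3-[5,7-bis(benzyloxy)-4-oxo-2-phenyl-4H-chromen-8-yl]-5-[4-(benzyloxy)-3-methoxyphenyl]-N-methoxy-N-methylpentanamide, via trifluoroacetic mixed anhydride 12 (not isolated)
Conditions: (CF3CO)2O (1.5 equiv), CH2Cl2, 0 °C to rt
Reagents that add atoms: none
Why: Trifluoroacetic anhydride converts the acid into mixed anhydride 12, whose ionisation is assisted by the enol ether oxygen, and ring carbon C4a attacks the acyl carbon C4 in an intramolecular Friedel–Crafts acylation, with proton loss restoring the arene and giving the pyranone. The closest known reaction type is the classical acid-mediated cyclisation of 3-aryloxycinnamic acids to flavones, combined with trifluoroacetic-anhydride-promoted intramolecular acylation of polyalkoxyarenes. Ring C closes in a six-membered mode that is exo with respect to the acyl C=O (6-exo-trig on the anhydride, 6-exo-dig on the acylium ion) and forms only the C4–C4a bond. No stereocentre is created, and the existing benzylic centre is not α to a carbonyl and cannot ionise here, so the R configuration is carried through. The step needs site selectivity for C4a and chemoselectivity over the 2-phenyl ring, the dialkoxyaryl ring and the amide: O1 has only one free ortho carbon because C8 bears the chain, C4a is activated by three oxygens (O1 and the C5 benzyloxy group ortho, the C7 benzyloxy group para), and the amide is inert to the anhydride and to trifluoroacetic acid at this temperature. Any (E)-anhydride isomerises through the single-bond character of C2–C3 in the cation, so both alkene isomers should end as 13.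

Step 9
Reactants: 13 8-substituted 5,7-bis(benzyloxy)flavone
Product: 15 (3R)-3-[5,7-bis(benzyloxy)-3-hydroxy-4-oxo-2-phenyl-4H-chromen-8-yl]-5-[4-(benzyloxy)-3-methoxyphenyl]-N-methoxy-N-methylpentanamide, via flavone 2,3-epoxide 14 (not isolated)
Conditions: dimethyldioxirane (acetone solution, 3 equiv), CH2Cl2, 0 °C; then p-TsOH·H2O (cat.), rt
Reagents that add atoms: dimethyldioxirane, CC1(C)OO1
Why: Electrophilic epoxidation of the C2=C3 bond by the neutral dioxirane, followed by acid-catalysed opening of the epoxide at C2 (cation stabilised by O1 and the phenyl group) and loss of the C3 proton, is the known conversion of benzyl-protected flavones into 3-hydroxyflavones.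

Step 10
Reactants: 15 3-hydroxyflavone N-methoxy-N-methylamide; 16 (2-bromoethyl)benzene
Product: 18 5,7-bis(benzyloxy)-8-{(3R)-1-[4-(benzyloxy)-3-methoxyphenyl]-5-oxo-7-phenylheptan-3-yl}-3-hydroxy-2-phenyl-4H-chromen-4-one, via 2-phenylethylmagnesium bromide 17 (not isolated)
Conditions: 16, Mg, THF, rt; then 15 (3 equiv of 17 per 15), THF, −20 to 0 °C; then 1 M HCl, 0 °C
Reagents that add atoms: none
Why: Weinreb ketone synthesis in which the first equivalent of Grignard reagent deprotonates the 3-hydroxyl, the resulting electron-rich magnesium flavonolate resists attack at C4 and C2, and the amide gives a chelated adduct that releases the ketone only on acid quench, so no tertiary alcohol should form.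

Step 11
Reactants: 18 tribenzyl ether of the target
Product: 19 8-[(3R)-1-(4-hydroxy-3-methoxyphenyl)-5-oxo-7-phenylheptan-3-yl]-3,5,7-trihydroxy-2-phenyl-4H-chromen-4-one (CNP0164153.1)
Conditions: H2 (1 atm), 10% Pd/C, EtOAc/MeOH, rt
Reagents that add atoms: none
Why: Catalytic hydrogenolysis of the three aryl benzyl ethers over palladium on carbon under neutral conditions should leave the aliphatic ketone, the flavonol C2=C3 bond and the benzylic stereocentre (C–C bonds only) untouched.

**Compound list**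
1 | 5,7-dihydroxycoumarin | O=c1ccc2c(O)cc(O)cc2o1 | starting material
2 | 5,7-bis(benzyloxy)coumarin | O=c1ccc2c(OCc3ccccc3)cc(OCc3ccccc3)cc2o1 | intermediate
3 | homovanillyl alcohol | COc1cc(CCO)ccc1O | starting material
4 | 2-[4-(benzyloxy)-3-methoxyphenyl]ethanol | COc1cc(CCO)ccc1OCc1ccccc1 | intermediate
5 | 1-(benzyloxy)-4-(2-bromoethyl)-2-methoxybenzene | COc1cc(CCBr)ccc1OCc1ccccc1 | intermediate
6 | 2-[4-(benzyloxy)-3-methoxyphenyl]ethylmagnesium bromide (not isolated) | COc1cc(CC[Mg]Br)ccc1OCc1ccccc1 | intermediate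
7 | (4R)-5,7-bis(benzyloxy)-4-{2-[4-(benzyloxy)-3-methoxyphenyl]ethyl}chroman-2-one | O=C1C[C@@H](CCc2ccc(OCc3ccccc3)c(OC)c2)c2c(OCc3ccccc3)cc(OCc3ccccc3)cc2O1 | intermediate
8 | (3R)-3-[2,4-bis(benzyloxy)-6-hydroxyphenyl]-5-[4-(benzyloxy)-3-methoxyphenyl]-N-methoxy-N-methylpentanamide | COc1cc(CC[C@H](CC(=O)N(C)OC)c2c(O)cc(OCc3ccccc3)cc2OCc2ccccc2)ccc1OCc1ccccc1 | intermediate
9 | ethyl phenylpropiolate | CCOC(=O)C#Cc1ccccc1 | starting material
10 | ethyl (2Z)-3-{3,5-bis(benzyloxy)-2-[(3R)-1-[4-(benzyloxy)-3-methoxyphenyl]-5-[methoxy(methyl)amino]-5-oxopentan-3-yl]phenoxy}-3-phenylprop-2-enoate | COc1cc(CC[C@H](CC(=O)N(C)OC)c2c(O/C(=C\C(=O)OCC)c3ccccc3)cc(OCc3ccccc3)cc2OCc2ccccc2)ccc1OCc1ccccc1 | intermediate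
11 | (2Z)-3-{3,5-bis(benzyloxy)-2-[(3R)-1-[4-(benzyloxy)-3-methoxyphenyl]-5-[methoxy(methyl)amino]-5-oxopentan-3-yl]phenoxy}-3-phenylprop-2-enoic acid (key-step precursor) | COc1cc(CC[C@H](CC(=O)N(C)OC)c2c(O/C(=C\C(=O)O)c3ccccc3)cc(OCc3ccccc3)cc2OCc2ccccc2)ccc1OCc1ccccc1 | intermediate
12 | mixed anhydride of 11 with trifluoroacetic acid (not isolated) | COc1cc(CC[C@H](CC(=O)N(C)OC)c2c(O/C(=C\C(=O)OC(=O)C(F)(F)F)c3ccccc3)cc(OCc3ccccc3)cc2OCc2ccccc2)ccc1OCc1ccccc1 | intermediate
13 | (3R)-3-[5,7-bis(benzyloxy)-4-oxo-2-phenyl-4H-chromen-8-yl]-5-[4-(benzyloxy)-3-methoxyphenyl]-N-methoxy-N-methylpentanamide (key-step product) | COc1cc(CC[C@H](CC(=O)N(C)OC)c2c(OCc3ccccc3)cc(OCc3ccccc3)c3c(=O)cc(-c4ccccc4)oc23)ccc1OCc1ccccc1 | intermediate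
14 | 2,3-epoxide of 13, both epoxide diastereomers (not isolated) | COc1cc(CC[C@H](CC(=O)N(C)OC)c2c(OCc3ccccc3)cc(OCc3ccccc3)c3c2OC2(c4ccccc4)OC2C3=O)ccc1OCc1ccccc1 | intermediate
15 | (3R)-3-[5,7-bis(benzyloxy)-3-hydroxy-4-oxo-2-phenyl-4H-chromen-8-yl]-5-[4-(benzyloxy)-3-methoxyphenyl]-N-methoxy-N-methylpentanamide | COc1cc(CC[C@H](CC(=O)N(C)OC)c2c(OCc3ccccc3)cc(OCc3ccccc3)c3c(=O)c(O)c(-c4ccccc4)oc23)ccc1OCc1ccccc1 | intermediate
16 | (2-bromoethyl)benzene | BrCCc1ccccc1 | starting material
17 | 2-phenylethylmagnesium bromide (not isolated) | Br[Mg]CCc1ccccc1 | intermediate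
18 | 5,7-bis(benzyloxy)-8-{(3R)-1-[4-(benzyloxy)-3-methoxyphenyl]-5-oxo-7-phenylheptan-3-yl}-3-hydroxy-2-phenyl-4H-chromen-4-one | COc1cc(CC[C@H](CC(=O)CCc2ccccc2)c2c(OCc3ccccc3)cc(OCc3ccccc3)c3c(=O)c(O)c(-c4ccccc4)oc23)ccc1OCc1ccccc1 | intermediate
19 | 8-[(3R)-1-(4-hydroxy-3-methoxyphenyl)-5-oxo-7-phenylheptan-3-yl]-3,5,7-trihydroxy-2-phenyl-4H-chromen-4-one | COc1cc(CC[C@H](CC(=O)CCc2ccccc2)c2c(O)cc(O)c3c(=O)c(O)c(-c4ccccc4)oc23)ccc1O | target

**Step count**
Total steps: 11. Longest linear sequence: 10 steps (steps 2 to 11, from homovanillyl alcohol 3).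

**Steps most likely to fail, with fallbacks**

Step 4. The conjugate addition may be slow on this electron-rich coumarin with a peri benzyloxy group at C5, so that uncatalysed background addition or 1,2-addition to the lactone erodes the facial selectivity. The fallback builds the same lactone by organocatalysis instead of by addition to the coumarin. It sets out from Grignard reagent 6, which is added to 3-(dimethylamino)acrolein (CN(C)/C=C/C=O) in THF at 0 °C and hydrolysed with dilute HCl to give the enal (E)-5-[4-(benzyloxy)-3-methoxyphenyl]pent-2-enal F1. Iminium-catalysed Friedel–Crafts alkylation of purchased 3,5-bis(benzyloxy)phenol (Oc1cc(OCc2ccccc2)cc(OCc2ccccc2)c1) with F1 follows, using the antipode of 2-[diphenyl(trimethylsilyloxy)methyl]pyrrolidine that gives 4R (20 mol%), PhCO2H, toluene, 0 °C. Attack by a carbon ortho to the hydroxyl and closure to the hemiacetal should give the lactol (4R)-5,7-bis(benzyloxy)-4-{2-[4-(benzyloxy)-3-methoxyphenyl]ethyl}chroman-2-ol F2. Oxidation of the lactol (PhI(OAc)2, TEMPO cat., CH2Cl2, rt) comes back to the route at 7.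

Step 8. Ring closure may be outrun by intermolecular trifluoroacetylation of the free, doubly activated ring carbon between the two benzyloxy groups, by acid-induced loss of a benzyl group, or by hydrolytic cleavage of the enol ether. The fallback closes ring C at O1–C2 instead, by the Baker–Venkataraman sequence, and sets out from phenol 8.
- C-Acetylation ortho to the hydroxyl (Ac2O, BF3·OEt2, the boron chelate favouring the ortho-hydroxy ketone) should give the ortho-hydroxyacetophenone (3R)-3-[3-acetyl-4,6-bis(benzyloxy)-2-hydroxyphenyl]-5-[4-(benzyloxy)-3-methoxyphenyl]-N-methoxy-N-methylpentanamide F3.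
- O-Benzoylation (BzCl, pyridine) gives the aryl benzoate F4.
- Baker–Venkataraman rearrangement (KOH, pyridine, 50 °C) gives the 1,3-diketone F5.
- Cyclodehydration (p-TsOH·H2O, toluene, 80 °C) comes back to the route at 13.

Step 9. Epoxidation of the electron-poor C2=C3 bond is slow, and the excess dioxirane may meanwhile oxidise benzylic C–H bonds of the benzyl ethers or the dialkoxyaryl ring. The fallback brings the C3 oxygen in as a benzyl ether with the acyl unit, so no late oxidation is needed; it sets out from phenol 8 and replaces steps 6 to 9.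
- C-Acylation ortho to the hydroxyl with benzyloxyacetic anhydride (O=C(COCc1ccccc1)OC(=O)COCc1ccccc1) and BF3·OEt2 should give the ortho-hydroxyaryl benzyloxymethyl ketone F6.
- Benzoylation (BzCl, pyridine) gives the aryl benzoate F7.
- Baker–Venkataraman rearrangement (KOH, pyridine, 50 °C) gives the 2-benzyloxy-1,3-diketone F8.
- Cyclodehydration (p-TsOH·H2O, toluene, 80 °C) gives the 3-benzyloxyflavone N-methoxy-N-methylamide F9.
- Grignard reagent 17 (THF, −20 to 0 °C, then 1 M HCl) converts the amide into the 3-benzyloxyflavone ketone F10.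
- Hydrogenolysis (H2, 10% Pd/C, EtOAc/MeOH) removes all four benzyl groups and comes back to the route at 19.

**Further compounds**
F1 | step 4 | (E)-5-[4-(benzyloxy)-3-methoxyphenyl]pent-2-enal | COc1cc(CC/C=C/C=O)ccc1OCc1ccccc1
F2 | step 4 | (4R)-5,7-bis(benzyloxy)-4-{2-[4-(benzyloxy)-3-methoxyphenyl]ethyl}chroman-2-ol (anomer mixture) | OC1C[C@@H](CCc2ccc(OCc3ccccc3)c(OC)c2)c2c(OCc3ccccc3)cc(OCc3ccccc3)cc2O1
F3 | step 8 | (3R)-3-[3-acetyl-4,6-bis(benzyloxy)-2-hydroxyphenyl]-5-[4-(benzyloxy)-3-methoxyphenyl]-N-methoxy-N-methylpentanamide | COc1cc(CC[C@H](CC(=O)N(C)OC)c2c(O)c(C(C)=O)c(OCc3ccccc3)cc2OCc2ccccc2)ccc1OCc1ccccc1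
F4 | step 8 | (3R)-3-[3-acetyl-2-(benzoyloxy)-4,6-bis(benzyloxy)phenyl]-5-[4-(benzyloxy)-3-methoxyphenyl]-N-methoxy-N-methylpentanamide | COc1cc(CC[C@H](CC(=O)N(C)OC)c2c(OC(=O)c3ccccc3)c(C(C)=O)c(OCc3ccccc3)cc2OCc2ccccc2)ccc1OCc1ccccc1
F5 | step 8 | (3R)-3-[4,6-bis(benzyloxy)-2-hydroxy-3-(3-oxo-3-phenylpropanoyl)phenyl]-5-[4-(benzyloxy)-3-methoxyphenyl]-N-methoxy-N-methylpentanamide | COc1cc(CC[C@H](CC(=O)N(C)OC)c2c(O)c(C(=O)CC(=O)c3ccccc3)c(OCc3ccccc3)cc2OCc2ccccc2)ccc1OCc1ccccc1
F6 | step 9 | (3R)-3-{4,6-bis(benzyloxy)-3-[(benzyloxy)acetyl]-2-hydroxyphenyl}-5-[4-(benzyloxy)-3-methoxyphenyl]-N-methoxy-N-methylpentanamide | COc1cc(CC[C@H](CC(=O)N(C)OC)c2c(O)c(C(=O)COCc3ccccc3)c(OCc3ccccc3)cc2OCc2ccccc2)ccc1OCc1ccccc1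
F7 | step 9 | (3R)-3-{2-(benzoyloxy)-4,6-bis(benzyloxy)-3-[(benzyloxy)acetyl]phenyl}-5-[4-(benzyloxy)-3-methoxyphenyl]-N-methoxy-N-methylpentanamide | COc1cc(CC[C@H](CC(=O)N(C)OC)c2c(OC(=O)c3ccccc3)c(C(=O)COCc3ccccc3)c(OCc3ccccc3)cc2OCc2ccccc2)ccc1OCc1ccccc1
F8 | step 9 | (3R)-3-{4,6-bis(benzyloxy)-3-[2-(benzyloxy)-3-oxo-3-phenylpropanoyl]-2-hydroxyphenyl}-5-[4-(benzyloxy)-3-methoxyphenyl]-N-methoxy-N-methylpentanamide | COc1cc(CC[C@H](CC(=O)N(C)OC)c2c(O)c(C(=O)C(OCc3ccccc3)C(=O)c3ccccc3)c(OCc3ccccc3)cc2OCc2ccccc2)ccc1OCc1ccccc1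
F9 | step 9 | (3R)-5-[4-(benzyloxy)-3-methoxyphenyl]-N-methoxy-N-methyl-3-[3,5,7-tris(benzyloxy)-4-oxo-2-phenyl-4H-chromen-8-yl]pentanamide | COc1cc(CC[C@H](CC(=O)N(C)OC)c2c(OCc3ccccc3)cc(OCc3ccccc3)c3c(=O)c(OCc4ccccc4)c(-c4ccccc4)oc23)ccc1OCc1ccccc1
F10 | step 9 | 3,5,7-tris(benzyloxy)-8-{(3R)-1-[4-(benzyloxy)-3-methoxyphenyl]-5-oxo-7-phenylheptan-3-yl}-2-phenyl-4H-chromen-4-one | COc1cc(CC[C@H](CC(=O)CCc2ccccc2)c2c(OCc3ccccc3)cc(OCc3ccccc3)c3c(=O)c(OCc4ccccc4)c(-c4ccccc4)oc23)ccc1OCc1ccccc1
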